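## The problem

Kazinol H (25) is a 2-arylchroman (flavan): ring C (O1, C2, C3, C4) is fused to ring A at C4a/C8a and carries ring B at C2. Ring A has a free hydroxyl at C7 and, ortho to it at C6, a 1,1-dimethylallyl (reverse prenyl) group whose quaternary carbon is bonded directly to the arene. Ring B is substituted at five of six positions: C1' bears C2, C2' a prenyl group, C3'/C4' are bridged by a 2,2-dimethylchromene (ring D, closed through O4'), and C5' carries a second free hydroxyl. The two oxygens O4' and O5' of a catechol therefore have to be told apart. C2 is the only stereocentre (S); nothing else in the molecule can direct it, so it must come from a reagent or catalyst. Once set it is fragile: C2 is benzylic to ring B and O4' is para to C1', so the C2–O1 bond ionises readily to a para-alkoxybenzyl cation under acid or when the oxygen is activated. The three alkenes (trisubstituted prenyl, terminal vinyl on a quaternary carbon, styrene-like chromene) rule out hydrogenation, strong acid and electrophilic reagents late in the route, and the phenols must be unmasked without acid or hydrogen. The enabling feature is that O1–C8a is an aryl–oxygen bond: with bromine on C8a and the oxygen already on C2 as a secondary carbinol, ring C can be closed by metal-catalysed coupling without breaking any bond at C2. That carbinol is the reduction product of an aryl ketone, a substrate class for which catalyst-controlled reduction is dependable.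

## Retrosynthesis

**Unmasking (25 from 24).** The two O–Si bonds are cut last. Triisopropylsilyl ethers are chosen because they must survive an amide base, formic acid–triethylamine, aqueous phosphate and hot carbonate, yet leave with fluoride. Methyl or benzyl ethers would need boron tribromide or hydrogen, which the alkenes and the C2–O1 bond would not tolerate. The precursor is the bis-silyl flavan 24.

**Ring C (24 from 23).** The O1–C8a bond is cut, giving bromo alcohol 23. The neighbouring cut O1–C2 (Mitsunobu or acid closure of a phenol onto the carbinol) makes a bond at the ionisable benzylic carbon and puts the stereocentre at risk. A C4–C4a cut would need electrophilic aromatic substitution with acid and a regiochemical choice on ring A. Cutting the aryl–oxygen bond makes C2 a spectator. The forward reaction has to make reductive elimination of the aryl–oxygen bond faster than β-hydride elimination of a benzylic palladium alkoxide.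

**The stereocentre (23 from 22).** The C2–H bond is cut to give the achiral dihydrochalcone-type ketone 22. The two flanks of the carbonyl differ as strongly as they can (ortho-substituted aryl against a CH2CH2Ar chain), which is the situation asymmetric transfer hydrogenation handles best. The alkenes and the aryl bromide must be left alone, which excludes hydrogen gas and borane in excess.

**Joining the halves (22 from 20 and 8).** The C3–C4 bond is cut between the α-carbon of methyl ketone 20 and the benzylic carbon of bromide 8. A C2–C3 cut would need a homobenzylic organometallic carrying an aryl bromide. A C4–C4a cut would need a selective sp2–sp3 coupling on a dihalide. The chosen cut gives two fragments of similar size, each derived from a commercial bromobenzaldehyde, and asks only for monoalkylation of a ketone enolate that can enolise on one side.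

**Ring A fragment (8 from 1 and 2).** Bromide 8 goes back through alcohol 7 and aldehyde 6 to phenol 5. The bond between the arene and the quaternary carbon is then cut by a retro-Claisen step to prenyl ether 3, made from 2-bromo-4-hydroxybenzaldehyde 1 and prenyl bromide 2. The sigmatropic shift inverts the allyl termini, which is what turns a prenyl ether into a 1,1-dimethylallyl group. The bromine and the future C4 are already in place in 1, and the bromine hinders the wrong ortho position. A γ-selective cross-coupling would need a second, selectively addressable halogen.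

**Ring B side chain (20 from 16 and 17).** Ketone 20 comes from aldehyde 18 through carbinol 19 (C–CH3 cut, Grignard addition then oxidation). Aldehyde 18 is cut at the aryl–CH2 bond into bromochromene 16 and prenylboronate 17. The coupling is placed after chromene formation because the terminal alkyne of the chromene precursor would itself couple with an aryl bromide under palladium. The forward step must deliver the linear allyl isomer.

**Ring D and the catechol (16 from 9 and 11).** Chromene 16 is opened by retro-electrocyclisation and retro-Claisen to aryl propargyl ether 13, which comes from phenol 12. Phenol 12 is cut at the ether oxygen into catechol 10 and 3-chloro-3-methylbut-1-yne 11, and 10 is the demethylation product of 2-bromo-4,5-dimethoxybenzaldehyde 9. Demethylation has to be first, since no prenyl or chromene group would survive boron tribromide. The two hydroxyls of 10 are distinguished by acidity: the one para to the formyl group is alkylated and the other is silylated. Rearrangement of 13 is unambiguous because only one ortho position can rearomatise.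

## Roads not taken

**Alternative 1:** one-pot 1,1-aryl-oxygenation of an allylphenol.

- *Cut and key step.* C2–C1' and O1–C2 are cut together. With Pd(OAc)2, a chiral pyridine–oxazoline ligand and benzoquinone, the ring B boronic acid A2 would add to the terminal alkene carbon of 2-allyl-5-(prenyloxy)phenol A1. Palladium would walk back to that carbon and the phenol oxygen would attack it, giving the 7-prenyloxy flavan A3 with ring C and C2 made in one step.
- *Merits.* It replaces fragment union, reduction and ring closure (steps 13–15 here) by one operation. It needs no ring A bromide and no methyl ketone, and A1 is very simple. It is clearly shorter and more convergent.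
- *Weak points.* A2 is an ortho-substituted, electron-rich boronic acid, prone to protodeboronation and homocoupling under oxidative conditions. The divalent palladium oxidant also meets a prenyl ether, a prenyl group and a chromene alkene, all open to Heck or Wacker-type chemistry. The C–O bond forms at a π-benzyl cation stabilised by O4', the same feature that makes C2 ionisable, so the enantioselectivity rests on a single ligand–substrate match. A3 still lacks the reverse prenyl group; a late Claisen rearrangement of the 7-O-prenyl ether must choose between C6 and C8, both unsubstituted, on a molecule that already holds the stereocentre.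
- *Comparison.* The chosen plan is several steps longer. Against that, each selectivity is decided in a separate, well-understood event on a small molecule, and no oxidant meets the alkenes.

**Alternative 2:** double Claisen cascade for ring D and the reverse prenyl group.

- *Cut and key step.* The arene–quaternary carbon bond at C6, the C3'–C bond of the chromene and the O–C bond of ring D are cut. Heating flavan A4, which carries a 7-O-prenyl ether and a 4'-O-(1,1-dimethylpropargyl) ether, would rearrange both ethers in one flask and close ring D by oxa-6π electrocyclisation to give the 5'-silyl ether A5.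
- *Merits.* The two sigmatropic events run separately here (steps 2 and 9) are merged at the end. The fragments before union are simpler, ring A needs no silyl group, and only one desilylation remains. In step count this road is better.
- *Weak points.* On the flavan, C6 and C8 are both free ortho positions of O7 and nothing biases the shift toward C6. The prenyl ether needs a higher temperature than the propargyl ether, so the new chromene, the ortho-(1,1-dimethylallyl)phenol (which can close to a dihydrobenzofuran) and the ionisable C2–O1 bond are all held hot. A4 still needs ring C and C2, so this reorders the synthesis but does not replace the aryl–oxygen closure.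
- *Comparison.* The chosen plan spends about two extra steps. In return the regiochemistry is settled on a cheap benzaldehyde whose competing position is flanked by bromine, and the stereocentre is never heated above 70 °C.

**Alternative 3:** asymmetric ortho-quinone methide cycloaddition.

- *Cut and key step.* O1–C2 and C3–C4 are cut. A chiral BINOL-derived phosphoric acid would dehydrate the ring A 2-hydroxybenzyl alcohol A6 to its ortho-quinone methide, which would add the ring B styrene A7 in a [4+2] cycloaddition to give the bis(tert-butyldimethylsilyl) flavan A8.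
- *Merits.* Ring C and C2 arise in one metal-free catalytic step from two fragments of equal size. In convergence and step count it is at least as good as the chosen plan.
- *Weak points.* The quinone methide from A6 has an unsubstituted methide carbon and is prone to oligomerise. A7 is ortho-substituted and offers the catalyst no hydrogen-bond handle. The developing charge at C2 is stabilised by O4', so the addition may be stepwise and the product can re-ionise under the same acid, eroding the enantiomeric purity. The 1,1-dimethylallyl, prenyl and chromene alkenes are competing nucleophiles toward the quinone methide and the acid.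
- *Comparison.* The chosen plan is longer. It sets against this a stereocentre made by a ketone reduction with close analogy and a sequence in which no acid touches C2 afterwards.

Key step: step 15

Remark on the chemistry: flavan locants (O1, C2–C4, C4a–C8a, primed for ring B) are used for the target and chromene locants for ring B intermediates; the sense of induction in step 14 is assigned by analogy with acetophenone, for which the (S,S) catalyst gives the S alcohol.

## Route

Step 1
Reactants: 1 2-bromo-4-hydroxybenzaldehyde; 2 1-bromo-3-methylbut-2-ene (prenyl bromide)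
Product: 3 2-bromo-4-[(3-methylbut-2-en-1-yl)oxy]benzaldehyde
Conditions: K2CO3, DMF, rt
Reagents that add atoms: none
Why: Williamson ether synthesis; the acidic para-formyl phenol is alkylated cleanly on oxygen by the primary allylic bromide (SN2).

Step 2
Reactants: 3 2-bromo-4-[(3-methylbut-2-en-1-yl)oxy]benzaldehyde
Product: 5 2-bromo-4-hydroxy-5-(2-methylbut-3-en-2-yl)benzaldehyde, via Claisen dienone 4 (not isolated)
Conditions: PhNEt2, 190 °C
Reagents that add atoms: none
Why: Aromatic Claisen rearrangement; the [3,3] shift through a chair transition state should deliver the dimethyl-substituted allyl terminus to C5, the ortho position not flanked by bromine, and dienone 4 tautomerises to the phenol. The para position is blocked by the formyl group, so a para migration cannot rearomatise.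

Step 3
Reactants: 5 2-bromo-4-hydroxy-5-(2-methylbut-3-en-2-yl)benzaldehyde
Product: 6 2-bromo-5-(2-methylbut-3-en-2-yl)-4-[(triisopropylsilyl)oxy]benzaldehyde
Conditions: TIPSOTf, 2,6-lutidine, CH2Cl2, 0 °C to rt
Reagents that add atoms: triisopropylsilyl trifluoromethanesulfonate, CC(C)[Si](OS(=O)(=O)C(F)(F)F)(C(C)C)C(C)C
Why: O-silylation of a phenol; the silyl triflate is used because the hydroxyl is hindered by the neighbouring quaternary carbon.

Step 4
Reactants: 6 2-bromo-5-(2-methylbut-3-en-2-yl)-4-[(triisopropylsilyl)oxy]benzaldehyde
Product: 7 {2-bromo-5-(2-methylbut-3-en-2-yl)-4-[(triisopropylsilyl)oxy]phenyl}methanol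
Conditions: NaBH4, MeOH–THF, 0 °C
Reagents that add atoms: none
Why: Hydride reduction of an aldehyde; the aryl bromide, the alkene and the aryl silyl ether are inert to borohydride at 0 °C.

Step 5
Reactants: 7 {2-bromo-5-(2-methylbut-3-en-2-yl)-4-[(triisopropylsilyl)oxy]phenyl}methanol
Product: 8 1-bromo-2-(bromomethyl)-4-(2-methylbut-3-en-2-yl)-5-[(triisopropylsilyl)oxy]benzene
Conditions: CBr4, PPh3, CH2Cl2, 0 °C
Reagents that add atoms: carbon tetrabromide, BrC(Br)(Br)Br
Why: Appel bromination under neutral conditions, so the acid-sensitive 1,1-dimethylallyl group and the silyl ether are spared; the electron-rich benzylic bromide is used without storage.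

Step 6
Reactants: 9 2-bromo-4,5-dimethoxybenzaldehyde
Product: 10 2-bromo-4,5-dihydroxybenzaldehyde
Conditions: BBr3, CH2Cl2, −78 °C to rt; then H2O
Reagents that add atoms: none
Why: Lewis acid cleavage of aryl methyl ethers; it is placed first because no acid-sensitive group is present yet.

Step 7
Reactants: 10 2-bromo-4,5-dihydroxybenzaldehyde; 11 3-chloro-3-methylbut-1-yne
Product: 12 2-bromo-5-hydroxy-4-[(2-methylbut-3-yn-2-yl)oxy]benzaldehyde
Conditions: DBU (1.05 equiv), CuCl2·2H2O (cat.), MeCN, 0 °C
Reagents that add atoms: none
Why: Copper-catalysed O-propargylation of a phenoxide with a tertiary propargylic chloride; one equivalent of base deprotonates only the hydroxyl para to the formyl group (more acidic by about two pKa units), so the ether should form at O4, as in the known 4-O-selective alkylations of 3,4-dihydroxybenzaldehyde.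

Step 8
Reactants: 12 2-bromo-5-hydroxy-4-[(2-methylbut-3-yn-2-yl)oxy]benzaldehyde
Product: 13 2-bromo-4-[(2-methylbut-3-yn-2-yl)oxy]-5-[(triisopropylsilyl)oxy]benzaldehyde
Conditions: TIPSCl, imidazole, DMF, rt to 40 °C
Reagents that add atoms: triisopropylsilyl chloride, CC(C)[Si](Cl)(C(C)C)C(C)C
Why: Imidazole-promoted silylation of the remaining phenol; the mild chloride is chosen so that the tertiary propargylic ether is not ionised.

Step 9
Reactants: 13 2-bromo-4-[(2-methylbut-3-yn-2-yl)oxy]-5-[(triisopropylsilyl)oxy]benzaldehyde
Product: 16 5-bromo-2,2-dimethyl-8-[(triisopropylsilyl)oxy]-2H-chromene-6-carbaldehyde, via allenylphenol 14 (not isolated), via ortho-quinone methide 15 (not isolated)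
Conditions: PhNEt2, 180 °C
Reagents that add atoms: none
Why: Aryl propargyl ether Claisen rearrangement to C3, the only ortho position that can rearomatise, then enolisation to 14, 1,5-hydrogen shift to 15 and oxa-6π electrocyclisation closes ring D; this is the standard entry to 2,2-dimethylchromenes.

Step 10
Reactants: 16 5-bromo-2,2-dimethyl-8-[(triisopropylsilyl)oxy]-2H-chromene-6-carbaldehyde; 17 4,4,5,5-tetramethyl-2-(3-methylbut-2-en-1-yl)-1,3,2-dioxaborolane (prenylboronic acid pinacol ester)
Product: 18 2,2-dimethyl-5-(3-methylbut-2-en-1-yl)-8-[(triisopropylsilyl)oxy]-2H-chromene-6-carbaldehyde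
Conditions: Pd(OAc)2 (cat.), t-BuXPhos, K3PO4 (aq), MeCN, 70 °C
Reagents that add atoms: none
Why: Suzuki–Miyaura coupling of an allylic boronate; with a bulky monodentate di-tert-butyl biarylphosphine the allylpalladium intermediate can equilibrate to the primary σ-allyl form before reductive elimination, which should give the linear prenyl arene. No terminal alkyne remains to compete for the aryl bromide.

Step 11
Reactants: 18 2,2-dimethyl-5-(3-methylbut-2-en-1-yl)-8-[(triisopropylsilyl)oxy]-2H-chromene-6-carbaldehyde
Product: 19 rac-1-{2,2-dimethyl-5-(3-methylbut-2-en-1-yl)-8-[(triisopropylsilyl)oxy]-2H-chromen-6-yl}ethan-1-ol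
Conditions: MeMgBr, THF, −78 to 0 °C
Reagents that add atoms: methylmagnesium bromide, C[Mg]Br
Why: Grignard addition to an aldehyde; it brings in the carbon that becomes C3, and the racemic carbinol centre is removed in the next step.

Step 12
Reactants: 19 rac-1-{2,2-dimethyl-5-(3-methylbut-2-en-1-yl)-8-[(triisopropylsilyl)oxy]-2H-chromen-6-yl}ethan-1-ol
Product: 20 1-{2,2-dimethyl-5-(3-methylbut-2-en-1-yl)-8-[(triisopropylsilyl)oxy]-2H-chromen-6-yl}ethan-1-one
Conditions: Dess–Martin periodinane, NaHCO3, CH2Cl2, 0 °C to rt
Reagents that add atoms: none
Why: Dess–Martin oxidation of a secondary benzylic alcohol; the buffered, non-acidic conditions leave the prenyl and chromene alkenes untouched.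

Step 13
Reactants: 20 1-{2,2-dimethyl-5-(3-methylbut-2-en-1-yl)-8-[(triisopropylsilyl)oxy]-2H-chromen-6-yl}ethan-1-one; 8 1-bromo-2-(bromomethyl)-4-(2-methylbut-3-en-2-yl)-5-[(triisopropylsilyl)oxy]benzene
Product: 22 3-{2-bromo-5-(2-methylbut-3-en-2-yl)-4-[(triisopropylsilyl)oxy]phenyl}-1-{2,2-dimethyl-5-(3-methylbut-2-en-1-yl)-8-[(triisopropylsilyl)oxy]-2H-chromen-6-yl}propan-1-one, via lithium enolate 21 (not isolated)
Conditions: LiN(i-Pr)2, THF, −78 °C; then 8, −78 to 0 °C
Reagents that add atoms: none
Why: SN2 alkylation of a kinetic lithium enolate by a benzylic bromide forms C3–C4; the methyl ketone can enolise on one side only, the aryl bromide and silyl ethers are inert at low temperature, and a slight excess of enolate limits double alkylation.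

Step 14
Reactants: 22 3-{2-bromo-5-(2-methylbut-3-en-2-yl)-4-[(triisopropylsilyl)oxy]phenyl}-1-{2,2-dimethyl-5-(3-methylbut-2-en-1-yl)-8-[(triisopropylsilyl)oxy]-2H-chromen-6-yl}propan-1-one
Product: 23 (1S)-3-{2-bromo-5-(2-methylbut-3-en-2-yl)-4-[(triisopropylsilyl)oxy]phenyl}-1-{2,2-dimethyl-5-(3-methylbut-2-en-1-yl)-8-[(triisopropylsilyl)oxy]-2H-chromen-6-yl}propan-1-ol
Conditions: RuCl(p-cymene)[(S,S)-TsDPEN] (cat.), HCO2H–Et3N (5:2), CH2Cl2, 30 °C
Reagents that add atoms: none
Why: Noyori asymmetric transfer hydrogenation of an aryl alkyl ketone; hydride and proton pass from the Ru–H/N–H pair through a six-membered transition state in which a CH/π contact between the p-cymene ligand and ring B fixes the aryl group, so the (S,S) catalyst should give the S carbinol as it does with acetophenone. Isolated and styrene-like alkenes and the aryl bromide are not reduced.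

Step 15
Reactants: 23 (1S)-3-{2-bromo-5-(2-methylbut-3-en-2-yl)-4-[(triisopropylsilyl)oxy]phenyl}-1-{2,2-dimethyl-5-(3-methylbut-2-en-1-yl)-8-[(triisopropylsilyl)oxy]-2H-chromen-6-yl}propan-1-ol
Product: 24 (2S)-kazinol H 7,5'-bis(triisopropylsilyl) ether
Conditions: Pd(OAc)2 (5 mol %), rac-2-(di-tert-butylphosphino)-1,1'-binaphthyl (6 mol %), Cs2CO3, toluene, 70 °C
Reagents that add atoms: none
Why: Pd(OAc)2 is reduced in the flask to zerovalent palladium, which inserts into the C8a–Br bond of 23; carbonate deprotonates the coordinated carbinol and bromide is displaced to give a seven-membered aryl(alkoxo)palladium oxapalladacycle. Reductive elimination from this divalent palladium species forms O1–C8a and closes ring C as a six-membered ring (closure by reductive elimination from the seven-membered metallacycle, formally a 6-exo attack of oxygen on the ipso carbon). The closest known reaction type is the palladium-catalysed intramolecular etherification of aryl bromides with secondary alcohols to 2-substituted chromans, which proceeds without loss of configuration at the carbinol carbon. No stereocentre is created: C2 was set in step 14, none of its bonds is broken, and the CIP ranking O > C1' > C3 > H is unchanged, so S is carried through with retention. The selectivity the step needs is reductive elimination over β-hydride elimination of the benzylic palladium alkoxide, which would return ketone 22 with loss of bromine; the bulky, electron-rich di-tert-butyl biarylphosphine keeps palladium monoligated and speeds C–O bond formation. The substrate secures chemoselectivity: the C8a bromide is the only halide, the vinyl group of the reverse prenyl unit is para to it and the ring B alkenes are remote, so no intramolecular Heck path exists, and the aryl silyl ethers tolerate anhydrous Cs2CO3 in toluene.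

Step 16
Reactants: 24 (2S)-kazinol H 7,5'-bis(triisopropylsilyl) ether
Product: 25 kazinol H, (2S)-configured
Conditions: n-Bu4NF, AcOH, THF, 0 °C
Reagents that add atoms: none
Why: Fluoride cleaves both aryl O–Si bonds; acetic acid buffers the phenoxides so that the electron-rich rings are not oxidised, and C2–O1 sees neither strong acid nor strong base.

## Compound list

1 | 2-bromo-4-hydroxybenzaldehyde | O=Cc1ccc(O)cc1Br | starting material
2 | 1-bromo-3-methylbut-2-ene (prenyl bromide) | CC(C)=CCBr | starting material
3 | 2-bromo-4-[(3-methylbut-2-en-1-yl)oxy]benzaldehyde | O=Cc1ccc(OCC=C(C)C)cc1Br | intermediate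
4 | 6-bromo-3-(2-methylbut-3-en-2-yl)-4-oxocyclohexa-1,5-diene-1-carbaldehyde (racemic Claisen dienone, not isolated) | O=CC1=CC(C(C)(C)C=C)C(=O)C=C1Br | intermediate
5 | 2-bromo-4-hydroxy-5-(2-methylbut-3-en-2-yl)benzaldehyde | O=Cc1cc(C(C)(C)C=C)c(O)cc1Br | intermediate
6 | 2-bromo-5-(2-methylbut-3-en-2-yl)-4-[(triisopropylsilyl)oxy]benzaldehyde | O=Cc1cc(C(C)(C)C=C)c(O[Si](C(C)C)(C(C)C)C(C)C)cc1Br | intermediate
7 | {2-bromo-5-(2-methylbut-3-en-2-yl)-4-[(triisopropylsilyl)oxy]phenyl}methanol | OCc1cc(C(C)(C)C=C)c(O[Si](C(C)C)(C(C)C)C(C)C)cc1Br | intermediate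
8 | 1-bromo-2-(bromomethyl)-4-(2-methylbut-3-en-2-yl)-5-[(triisopropylsilyl)oxy]benzene | BrCc1cc(C(C)(C)C=C)c(O[Si](C(C)C)(C(C)C)C(C)C)cc1Br | intermediate
9 | 2-bromo-4,5-dimethoxybenzaldehyde | COc1cc(Br)c(C=O)cc1OC | starting material
10 | 2-bromo-4,5-dihydroxybenzaldehyde | O=Cc1cc(O)c(O)cc1Br | intermediate
11 | 3-chloro-3-methylbut-1-yne | C#CC(C)(C)Cl | starting material
12 | 2-bromo-5-hydroxy-4-[(2-methylbut-3-yn-2-yl)oxy]benzaldehyde | O=Cc1cc(O)c(OC(C)(C)C#C)cc1Br | intermediate
13 | 2-bromo-4-[(2-methylbut-3-yn-2-yl)oxy]-5-[(triisopropylsilyl)oxy]benzaldehyde | O=Cc1cc(O[Si](C(C)C)(C(C)C)C(C)C)c(OC(C)(C)C#C)cc1Br | intermediate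
14 | 2-bromo-4-hydroxy-3-(3-methylbuta-1,2-dien-1-yl)-5-[(triisopropylsilyl)oxy]benzaldehyde (allenylphenol, not isolated) | O=Cc1cc(O[Si](C(C)C)(C(C)C)C(C)C)c(O)c(C=C=C(C)C)c1Br | intermediate
15 | 2-bromo-3-(3-methylbut-2-en-1-ylidene)-4-oxo-5-[(triisopropylsilyl)oxy]cyclohexa-1,5-diene-1-carbaldehyde (ortho-quinone methide, not isolated) | O=CC1=C(Br)C(=CC=C(C)C)C(=O)C(O[Si](C(C)C)(C(C)C)C(C)C)=C1 | intermediate
16 | 5-bromo-2,2-dimethyl-8-[(triisopropylsilyl)oxy]-2H-chromene-6-carbaldehyde | O=Cc1cc(O[Si](C(C)C)(C(C)C)C(C)C)c2c(c1Br)C=CC(C)(C)O2 | intermediate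
17 | 4,4,5,5-tetramethyl-2-(3-methylbut-2-en-1-yl)-1,3,2-dioxaborolane (prenylboronic acid pinacol ester) | CC(C)=CCB1OC(C)(C)C(C)(C)O1 | starting material
18 | 2,2-dimethyl-5-(3-methylbut-2-en-1-yl)-8-[(triisopropylsilyl)oxy]-2H-chromene-6-carbaldehyde | O=Cc1cc(O[Si](C(C)C)(C(C)C)C(C)C)c2c(c1CC=C(C)C)C=CC(C)(C)O2 | intermediate
19 | rac-1-{2,2-dimethyl-5-(3-methylbut-2-en-1-yl)-8-[(triisopropylsilyl)oxy]-2H-chromen-6-yl}ethan-1-ol | CC(O)c1cc(O[Si](C(C)C)(C(C)C)C(C)C)c2c(c1CC=C(C)C)C=CC(C)(C)O2 | intermediate
20 | 1-{2,2-dimethyl-5-(3-methylbut-2-en-1-yl)-8-[(triisopropylsilyl)oxy]-2H-chromen-6-yl}ethan-1-one | CC(=O)c1cc(O[Si](C(C)C)(C(C)C)C(C)C)c2c(c1CC=C(C)C)C=CC(C)(C)O2 | intermediate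
21 | lithium 1-{2,2-dimethyl-5-(3-methylbut-2-en-1-yl)-8-[(triisopropylsilyl)oxy]-2H-chromen-6-yl}ethen-1-olate (enolate, not isolated) | [Li]OC(=C)c1cc(O[Si](C(C)C)(C(C)C)C(C)C)c2c(c1CC=C(C)C)C=CC(C)(C)O2 | intermediate
22 | 3-{2-bromo-5-(2-methylbut-3-en-2-yl)-4-[(triisopropylsilyl)oxy]phenyl}-1-{2,2-dimethyl-5-(3-methylbut-2-en-1-yl)-8-[(triisopropylsilyl)oxy]-2H-chromen-6-yl}propan-1-one | O=C(CCc1cc(C(C)(C)C=C)c(O[Si](C(C)C)(C(C)C)C(C)C)cc1Br)c1cc(O[Si](C(C)C)(C(C)C)C(C)C)c2c(c1CC=C(C)C)C=CC(C)(C)O2 | intermediate
23 | (1S)-3-{2-bromo-5-(2-methylbut-3-en-2-yl)-4-[(triisopropylsilyl)oxy]phenyl}-1-{2,2-dimethyl-5-(3-methylbut-2-en-1-yl)-8-[(triisopropylsilyl)oxy]-2H-chromen-6-yl}propan-1-ol | O[C@H](c1cc(O[Si](C(C)C)(C(C)C)C(C)C)c2c(c1CC=C(C)C)C=CC(C)(C)O2)CCc1cc(C(C)(C)C=C)c(O[Si](C(C)C)(C(C)C)C(C)C)cc1Br | intermediate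
24 | (2S)-kazinol H 7,5'-bis(triisopropylsilyl) ether | C=CC(C)(C)c1cc2c(cc1O[Si](C(C)C)(C(C)C)C(C)C)O[C@H](c1cc(O[Si](C(C)C)(C(C)C)C(C)C)c3c(c1CC=C(C)C)C=CC(C)(C)O3)CC2 | intermediate
25 | kazinol H, (2S) | C=CC(C)(C)c1cc2c(cc1O)O[C@H](c1cc(O)c3c(c1CC=C(C)C)C=CC(C)(C)O3)CC2 | target

## Step count and risks

Total step count: 16. Longest linear sequence: 11 steps (9 to 25, steps 6–16); the ring A branch (1 to 8, steps 1–5) joins at step 13.

**Step 15 (key step).** The most likely failure is β-hydride elimination of the benzylic palladium alkoxide, which would oxidise the carbinol back to the ketone and reduce the C–Br bond. A second is sluggish oxidative addition at the fairly electron-rich ring A bromide. Fallback: the closure is moved from palladium to copper. From 23, copper iodide CuI with 3,4,7,8-tetramethyl-1,10-phenanthroline and Cs2CO3 in toluene at 110 °C (Ullmann-type etherification) would give 24 directly. A copper alkoxide has no facile β-hydride pathway, and the same O1–C8a bond is formed with C2 untouched. No new compound arises.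

**Step 2.** Rearrangement may leak to the ortho position next to bromine, and the product may react further at 190 °C (ring closure of the ortho-(1,1-dimethylallyl)phenol onto its alkene, or loss of the C5 unit by fragmentation). Fallback: the quaternary carbon is attached by cross-coupling, not by sigmatropy. From 1, iodination with N-iodosuccinimide at the unhindered ortho position would give 2-bromo-4-hydroxy-5-iodobenzaldehyde F1. A γ-selective Suzuki–Miyaura coupling of F1 with 17 (Pd(OAc)2, 1,1'-bis(di-tert-butylphosphino)ferrocene, K2CO3, aqueous THF, 40 °C), selective for the C–I bond, would return to the route at 5.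

**Step 7.** Alkylation may occur at the wrong hydroxyl or at both, and the free neighbouring hydroxyl may add to the alkyne. Fallback: the order of silylation and alkylation is inverted. From 10, excess TIPSCl and imidazole would give 2-bromo-4,5-bis[(triisopropylsilyl)oxy]benzaldehyde F2. The silyl ether para to the formyl group, whose phenoxide is the better leaving group, would be cleaved selectively with K2CO3 in MeOH at 0 °C to 2-bromo-4-hydroxy-5-[(triisopropylsilyl)oxy]benzaldehyde F3. Propargylation of F3 with 11 under the conditions of step 7 would rejoin the route at 13.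

**Step 10.** Reductive elimination may occur from the tertiary allylpalladium isomer, giving the branched product. The doubly ortho-substituted bromide may also insert slowly while 17 is lost to protodeboronation, and the silyl ether may suffer in aqueous phosphate. Fallback: the regiochemical question is removed by coupling an unsubstituted allyl group and building the trisubstituted alkene afterwards. From 16, Suzuki–Miyaura coupling with allylboronic acid pinacol ester would give 5-allyl-2,2-dimethyl-8-[(triisopropylsilyl)oxy]-2H-chromene-6-carbaldehyde F4. Cross-metathesis of F4 with 2-methylbut-2-ene and the second-generation Grubbs catalyst RuCl2(=CHPh)(H2IMes)(PCy3) in CH2Cl2 at 40 °C would return to the route at 18.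

**Step 13.** Proton transfer between the product ketone and the enolate may lead to double alkylation, and the electron-rich benzylic bromide 8 may decompose before it is consumed. Fallback: the union is made by carbonyl addition instead of substitution. From 20 and aldehyde 6, aldol addition of enolate 21 at −78 °C would give 3-{2-bromo-5-(2-methylbut-3-en-2-yl)-4-[(triisopropylsilyl)oxy]phenyl}-3-hydroxy-1-{2,2-dimethyl-5-(3-methylbut-2-en-1-yl)-8-[(triisopropylsilyl)oxy]-2H-chromen-6-yl}propan-1-one F5. Mesylation and elimination (MsCl, Et3N) would give (2E)-3-{2-bromo-5-(2-methylbut-3-en-2-yl)-4-[(triisopropylsilyl)oxy]phenyl}-1-{2,2-dimethyl-5-(3-methylbut-2-en-1-yl)-8-[(triisopropylsilyl)oxy]-2H-chromen-6-yl}prop-2-en-1-one F6. Conjugate reduction of F6 with [(Ph3P)CuH]6, which spares isolated alkenes and the aryl bromide, would return to the route at 22. Steps 4 and 5 would then be unnecessary.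

**Step 14.** The ortho-prenyl group twists the electron-rich aryl ketone, so hydride transfer may be slow or poorly face-selective, and the para-alkoxybenzylic carbinol may ionise in the formic acid medium and lose enantiomeric purity. Fallback: the mode of recognition is changed from ruthenium–ligand bifunctional hydride transfer to a Lewis-acid-organised borane reduction. From 22, Corey–Bakshi–Shibata reduction with (R)-2-methyl-CBS-oxazaborolidine and catecholborane in toluene at −78 °C should give 23 under non-acidic conditions; catecholborane does not hydroborate the alkenes at this temperature. No new compound arises.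

## Further compounds

F1 | step 2 | 2-bromo-4-hydroxy-5-iodobenzaldehyde | O=Cc1cc(I)c(O)cc1Br
F2 | step 7 | 2-bromo-4,5-bis[(triisopropylsilyl)oxy]benzaldehyde | O=Cc1cc(O[Si](C(C)C)(C(C)C)C(C)C)c(O[Si](C(C)C)(C(C)C)C(C)C)cc1Br
F3 | step 7 | 2-bromo-4-hydroxy-5-[(triisopropylsilyl)oxy]benzaldehyde | O=Cc1cc(O[Si](C(C)C)(C(C)C)C(C)C)c(O)cc1Br
F4 | step 10 | 5-allyl-2,2-dimethyl-8-[(triisopropylsilyl)oxy]-2H-chromene-6-carbaldehyde | O=Cc1cc(O[Si](C(C)C)(C(C)C)C(C)C)c2c(c1CC=C)C=CC(C)(C)O2
F5 | step 13 | 3-{2-bromo-5-(2-methylbut-3-en-2-yl)-4-[(triisopropylsilyl)oxy]phenyl}-3-hydroxy-1-{2,2-dimethyl-5-(3-methylbut-2-en-1-yl)-8-[(triisopropylsilyl)oxy]-2H-chromen-6-yl}propan-1-one (racemic) | O=C(CC(O)c1cc(C(C)(C)C=C)c(O[Si](C(C)C)(C(C)C)C(C)C)cc1Br)c1cc(O[Si](C(C)C)(C(C)C)C(C)C)c2c(c1CC=C(C)C)C=CC(C)(C)O2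
F6 | step 13 | (2E)-3-{2-bromo-5-(2-methylbut-3-en-2-yl)-4-[(triisopropylsilyl)oxy]phenyl}-1-{2,2-dimethyl-5-(3-methylbut-2-en-1-yl)-8-[(triisopropylsilyl)oxy]-2H-chromen-6-yl}prop-2-en-1-one | O=C(/C=C/c1cc(C(C)(C)C=C)c(O[Si](C(C)C)(C(C)C)C(C)C)cc1Br)c1cc(O[Si](C(C)C)(C(C)C)C(C)C)c2c(c1CC=C(C)C)C=CC(C)(C)O2
F0 | step 14 | none | none
F0 | step 15 | none | none
A1 | alternative 1 | 2-allyl-5-[(3-methylbut-2-en-1-yl)oxy]phenol | C=CCc1ccc(OCC=C(C)C)cc1O
A2 | alternative 1 | {8-[(tert-butyldimethylsilyl)oxy]-2,2-dimethyl-5-(3-methylbut-2-en-1-yl)-2H-chromen-6-yl}boronic acid | OB(O)c1cc(O[Si](C)(C)C(C)(C)C)c2c(c1CC=C(C)C)C=CC(C)(C)O2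
A3 | alternative 1 | (2S)-2-{8-[(tert-butyldimethylsilyl)oxy]-2,2-dimethyl-5-(3-methylbut-2-en-1-yl)-2H-chromen-6-yl}-7-[(3-methylbut-2-en-1-yl)oxy]chroman | CC(C)=CCOc1ccc2c(c1)O[C@H](c1cc(O[Si](C)(C)C(C)(C)C)c3c(c1CC=C(C)C)C=CC(C)(C)O3)CC2
A4 | alternative 2 | (2S)-2-{2-(3-methylbut-2-en-1-yl)-4-[(2-methylbut-3-yn-2-yl)oxy]-5-[(triisopropylsilyl)oxy]phenyl}-7-[(3-methylbut-2-en-1-yl)oxy]chroman | CC(C)=CCOc1ccc2c(c1)O[C@H](c1cc(O[Si](C(C)C)(C(C)C)C(C)C)c(OC(C)(C)C#C)cc1CC=C(C)C)CC2
A5 | alternative 2 | (2S)-kazinol H 5'-triisopropylsilyl ether | C=CC(C)(C)c1cc2c(cc1O)O[C@H](c1cc(O[Si](C(C)C)(C(C)C)C(C)C)c3c(c1CC=C(C)C)C=CC(C)(C)O3)CC2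
A6 | alternative 3 | 5-[(tert-butyldimethylsilyl)oxy]-2-(hydroxymethyl)-4-(2-methylbut-3-en-2-yl)phenol | OCc1cc(C(C)(C)C=C)c(O[Si](C)(C)C(C)(C)C)cc1O
A7 | alternative 3 | tert-butyl{[6-ethenyl-2,2-dimethyl-5-(3-methylbut-2-en-1-yl)-2H-chromen-8-yl]oxy}dimethylsilane | C=Cc1cc(O[Si](C)(C)C(C)(C)C)c2c(c1CC=C(C)C)C=CC(C)(C)O2
A8 | alternative 3 | (2S)-kazinol H 7,5'-bis(tert-butyldimethylsilyl) ether | C=CC(C)(C)c1cc2c(cc1O[Si](C)(C)C(C)(C)C)O[C@H](c1cc(O[Si](C)(C)C(C)(C)C)c3c(c1CC=C(C)C)C=CC(C)(C)O3)CC2
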